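**Retrosynthetic overview**

- Feature: ring B holds a 2-methylenecyclohexanol unit, with the secondary carbinol C7 bonded directly to C8 of the exocyclic C8=C17 alkene. C7–C8 is therefore cut to a C8 alkenyl iodide and a C7 aldehyde, and ring B is closed last (Nozaki–Hiyama–Kishi) on a ring A 19,6β-lactone that already carries C9 and the whole C11–C16 chain.
- After ring B: the lactone is reduced to the 6β,19-diol, O6 is benzoylated and C19 is re-oxidised to the acid.
- Before ring B: the C9–C10 bond and both of its centres come from an Ireland–Claisen rearrangement of a ring A C2 allylic ester of the C8–C15 acid. The C4 methyl group comes from alkylation of the lactone enolate, and C6/C7 from methylenation and hydroboration of a butenolide-derived lactone carbonyl.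
- Ring A (C4, C5) is made first, by a Diels–Alder reaction of a 5-menthyloxy butenolide with a 2-silyloxypentadiene. Ring order: ring A, then the oxolane (later lactone) ring, then ring B.

Key step: step 23

Remark on numbering: labdane numbers are used throughout (ring A C1–C5 and C10; ring B C5–C10; C17 on C8; C18 the α-methyl and C19 the β-carbon on C4; C20 the methyl on C10; chain C11–C16). α is the face of H5, β the face of C20.

Assumption: (5S)-5-[(1S,2R,5S)-menthyloxy]furan-2(5H)-one is bought as the enantiomer of the common (5R)-l-menthyloxy auxiliary; otherwise it is made in one step from 5-hydroxyfuran-2(5H)-one and (+)-menthol.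

**Route**

Step 1
Reactants: 1 hex-5-yn-1-ol
Product: 2 tert-butyl(hex-5-yn-1-yloxy)dimethylsilane
Conditions: TBSCl, imidazole, CH2Cl2, 0 to 23 °C
Reagents that add atoms: tert-butyldimethylsilyl chloride, CC(C)(C)[Si](C)(C)Cl
Why: Silylation of the primary alcohol (silyl ether formation) masks the hydroxyl for the organoaluminium chemistry of step 2 and leaves the terminal alkyne untouched.

Step 2
Reactants: 2 tert-butyl(hex-5-yn-1-yloxy)dimethylsilane
Product: 4 (E)-7-(tert-butyldimethylsilyloxy)-3-methylhept-2-en-1-ol, via alkenylalane 3 (not isolated)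
Conditions: Me3Al, Cp2ZrCl2 (cat.), CH2Cl2, 0 to 23 °C; then n-BuLi, (CH2O)n, THF, −30 to 23 °C
Reagents that add atoms: trimethylaluminium, C[Al](C)C; formaldehyde (as paraformaldehyde), C=O
Why: Zirconium-catalysed methylalumination (Negishi carboalumination) adds CH3 and aluminium syn across the alkyne with aluminium on the terminal carbon, and hydroxymethylation of the derived alanate goes with retention, so the later C13=C14 bond is formed as the E isomer.

Step 3
Reactants: 4 (E)-7-(tert-butyldimethylsilyloxy)-3-methylhept-2-en-1-ol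
Product: 5 (E)-7-(tert-butyldimethylsilyloxy)-3-methyl-1-(triisopropylsilyloxy)hept-2-ene
Conditions: TIPSCl, imidazole, DMF, 23 °C
Reagents that add atoms: triisopropylsilyl chloride, CC(C)[Si](Cl)(C(C)C)C(C)C
Why: Silylation of the allylic primary alcohol installs the C15 silyl ether that is carried to the last step.

Step 4
Reactants: 5 (E)-7-(tert-butyldimethylsilyloxy)-3-methyl-1-(triisopropylsilyloxy)hept-2-ene
Product: 6 (E)-5-methyl-7-(triisopropylsilyloxy)hept-5-en-1-ol
Conditions: PPTS, MeOH, 23 °C
Reagents that add atoms: none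
Why: Acid-catalysed methanolysis cleaves a primary TBS ether much faster than a primary TIPS ether (selective desilylation), which frees only the saturated terminus.

Step 5
Reactants: 6 (E)-5-methyl-7-(triisopropylsilyloxy)hept-5-en-1-ol
Product: 7 (E)-5-methyl-7-(triisopropylsilyloxy)hept-5-enoic acid
Conditions: TEMPO (cat.), PhI(OAc)2, MeCN/H2O 1:1, 23 °C
Reagents that add atoms: water, O
Why: The nitroxyl-catalysed oxidation takes an unhindered primary alcohol through the aldehyde hydrate to the carboxylic acid and spares the alkene and the allylic silyl ether.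

Step 6
Reactants: 8 (E)-pent-3-en-2-one
Product: 9 (E)-2-(tert-butyldimethylsilyloxy)penta-1,3-diene
Conditions: TBSOTf, Et3N, Et2O, 0 °C
Reagents that add atoms: tert-butyldimethylsilyl trifluoromethanesulfonate, CC(C)(C)[Si](C)(C)OS(=O)(=O)C(F)(F)F
Why: Soft enolisation of the methyl ketone (silyl enol ether formation) takes place at the methyl group and gives the 2-silyloxy diene with the E propenyl unit intact.

Step 7
Reactants: 9 (E)-2-(tert-butyldimethylsilyloxy)penta-1,3-diene; 10 (5S)-5-[(1S,2R,5S)-menthyloxy]furan-2(5H)-one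
Product: 11 Diels–Alder adduct (ring A 2-silyloxy-1-ene cis-fused at C4/C5 to the 19-menthyloxy lactone with C6=O; 4α-H 5α-H 10β-CH3)
Conditions: toluene, BHT (cat.), 115 °C, sealed tube
Reagents that add atoms: none
Why: In this Diels–Alder reaction the diene adds to the butenolide face anti to the menthyloxy group, which fixes C4 and C5, and the silyloxy group (para director) and the terminal methyl group (ortho director) both place C10 on the lactone α-carbon C5 and C3 on C4; the C10 methine formed here is erased in step 11.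

Step 8
Reactants: 11 Diels–Alder adduct
Product: 12 exocyclic enol ether (C6=C7H2 in place of the lactone carbonyl)
Conditions: Cp2TiMe2, toluene, 70 °C, dark
Reagents that add atoms: dimethyltitanocene, C[Ti](C)(C1C=CC=C1)C1C=CC=C1
Why: Petasis methylenation converts the lactone carbonyl into the enol ether under non-basic conditions, so C5 is not epimerised and the silyl enol ether and the acetal survive; the new carbon is C7.

Step 9
Reactants: 12 exocyclic enol ether
Product: 14 primary C7 alcohol (H6 cis to H5 and C7 cis to C10), via B-alkyl-9-BBN 13 (not isolated)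
Conditions: 9-BBN-H, THF, 0 to 23 °C; then NaBO3·4H2O, H2O
Reagents that add atoms: sodium perborate tetrahydrate NaBO3·4H2O, [Na+].[Na+].O[B-]1(O)OO[B-](O)(O)OO1
Why: Hydroboration–oxidation of the 1,1-disubstituted enol ether puts boron on C7 and delivers hydrogen to C6 from the convex face, anti to ring A on the neighbouring C5, which sets C6, while the bulky borane does not add to the trisubstituted silyl enol ether.

Step 10
Reactants: 14 primary C7 alcohol
Product: 15 7-O-(4-methoxybenzyl) ether
Conditions: NaH, PMBCl, n-Bu4NI (cat.), THF/DMF, 0 to 23 °C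
Reagents that add atoms: 4-methoxybenzyl chloride, COc1ccc(CCl)cc1
Why: Williamson etherification of the primary alkoxide gives an ether that survives the acidic, basic and organometallic steps up to step 21.

Step 11
Reactants: 15 7-O-(4-methoxybenzyl) ether
Product: 16 ring A enone (C2=O and C1=C10 with the C10 methyl group)
Conditions: Pd(OAc)2 (1.1 equiv), MeCN, 23 to 40 °C
Reagents that add atoms: none
Why: In the Saegusa–Ito oxidation palladation of the silyl enol ether at C1 and β-hydride elimination of the C10 hydrogen give the C1=C10 enone regiospecifically, because C2 carries no hydrogen.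

Step 12
Reactants: 16 ring A enone
Product: 17 2β allylic alcohol
Conditions: i-Bu2AlH, CH2Cl2, −78 °C
Reagents that add atoms: none
Why: 1,2-Reduction of the enone by the aluminium hydride from the convex α face of the cis-fused bicycle, away from the oxolane ring, should give the 2β alcohol.

Step 13
Reactants: 17 2β allylic alcohol; 7 (E)-5-methyl-7-(triisopropylsilyloxy)hept-5-enoic acid
Product: 18 2α allylic ester of acid 7
Conditions: PPh3, DIAD, THF, 0 to 23 °C
Reagents that add atoms: none
Why: Mitsunobu esterification inverts C2 by SN2 displacement of the oxyphosphonium group by the carboxylate, which puts the ester oxygen on the α face, trans to C6, as the [3,3] shift of step 14 requires.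

Step 14
Reactants: 18 2α allylic ester
Product: 22 lactol acid (C8 acid on the new C9 centre; quaternary C10 with 10β-CH3; C1=C2; C19 hemiacetal), via silyl ketene acetal 19 (not isolated), via trimethylsilyl ester 20 (not isolated), via acetal acid 21 (not isolated)
Conditions: LiN(i-Pr)2, THF, −78 °C; TMSCl, −78 to 60 °C; then AcOH/THF/H2O 3:1:1, 45 °C
Reagents that add atoms: water, O
Why: In this Ireland–Claisen rearrangement kinetic deprotonation in THF gives the (E)-silyl ketene acetal 19, which shifts suprafacially across the α face through a chair transition state (side chain over H1, silyloxy group over ring A), so that C10 takes its configuration from C2 and C9 from the ketene acetal geometry; the aqueous acetic acid work-up then cleaves the silyl ester and the menthyl acetal.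

Step 15
Reactants: 22 lactol acid
Product: 23 lactol acid with saturated ring A
Conditions: 2-nitrobenzenesulfonohydrazide, Et3N, CH2Cl2, 23 °C
Reagents that add atoms: none
Why: Diimide reduction (syn transfer of H2 from diazene made in the flask) saturates the cis-disubstituted C1=C2 bond much faster than the trisubstituted C13=C14 bond and touches neither the benzyl-type ether nor the lactol.

Step 16
Reactants: 23 lactol acid with saturated ring A
Product: 24 lactone acid (γ-lactone C19(=O)–O–C6; 4α-H)
Conditions: TEMPO (cat.), PhI(OAc)2, CH2Cl2, 23 °C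
Reagents that add atoms: none
Why: Nitroxyl-catalysed oxidation of the hemiacetal gives the γ-lactone whose carbonyl carbon is C19, while the carboxylic acid and the PMB ether are inert.

Step 17
Reactants: 24 lactone acid
Product: 25 lactone acid with quaternary C4 (4α-CH3 and C19 β)
Conditions: LiN(i-Pr)2 (2.5 equiv), THF, −78 °C; CH3I, −78 to −40 °C
Reagents that add atoms: iodomethane, CI
Why: In this enolate alkylation the second equivalent of base forms the lactone enolate at C4 (the carboxylate is not deprotonated at C9 at −78 °C), and CH3I attacks the convex α face, cis to H5 and anti to the 10β-methyl group.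

Step 18
Reactants: 25 lactone acid with quaternary C4
Product: 27 methyl ketone (C8=O with C17H3), via acid chloride 26 (not isolated)
Conditions: 1-chloro-N,N,2-trimethylprop-1-en-1-amine, CH2Cl2, 0 °C; then Me2CuLi, Et2O, −78 °C
Reagents that add atoms: lithium dimethylcuprate Me2CuLi, [Li+].C[Cu-]C
Why: The α-chloroenamine makes the acid chloride under neutral conditions, and acylation of the Gilman cuprate stops at the methyl ketone and leaves the hindered lactone untouched.

Step 19
Reactants: 27 methyl ketone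
Product: 28 enol triflate (C8(OTf)=C17H2)
Conditions: KN(SiMe3)2, THF, −78 °C; PhNTf2
Reagents that add atoms: N-phenylbis(trifluoromethanesulfonimide), O=S(=O)(N(c1ccccc1)S(=O)(=O)C(F)(F)F)C(F)(F)F
Why: Kinetic deprotonation occurs at the methyl group, because the C9 methine next to the quaternary C10 is far less accessible, and O-sulfonylation gives the 1-alken-2-yl triflate (enol triflate formation).

Step 20
Reactants: 28 enol triflate
Product: 29 alkenyl iodide (C8(I)=C17H2) with 7-O-PMB
Conditions: NaI, Ni(OAc)2·4H2O (cat.), cycloocta-1,5-diene (cat.), DMA/THF, 23 °C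
Reagents that add atoms: sodium iodide, [Na+].[I-]
Why: Nickel-catalysed triflate–iodide exchange (oxidative addition, halide exchange, reductive elimination) gives the 2-iodoalkene without moving the double bond.

Step 21
Reactants: 29 alkenyl iodide with 7-O-PMB
Product: 30 alkenyl iodide with free C7 alcohol
Conditions: DDQ, CH2Cl2/pH 7 buffer, 0 °C
Reagents that add atoms: none
Why: Oxidative cleavage of the 4-methoxybenzyl ether with DDQ frees the C7 alcohol and leaves the silyl ether, the alkenyl iodide and the lactone intact.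

Step 22
Reactants: 30 alkenyl iodide with free C7 alcohol
Product: 31 ring A lactone aldehyde carrying the C9 side chain and the C8 alkenyl iodide
Conditions: Dess–Martin periodinane, CH2Cl2, 0 to 23 °C
Reagents that add atoms: none
Why: Dess–Martin oxidation gives the α-acyloxy aldehyde under neutral conditions that do not epimerise C6, and the aldehyde is used at once.

Step 23
Reactants: 31 ring A lactone aldehyde
Product: 33 tricyclic 19,6β-lactone with 7α-hydroxyl and C8 methylene, via alkenylchromium dichloride 32 (not isolated)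
Conditions: CrCl2, NiCl2 (cat.), degassed DMF, 23 °C, 0.005 M
Reagents that add atoms: none
Why: CrCl2 reduces NiCl2 to zerovalent nickel, which inserts into the C8–I bond; transmetallation to trivalent chromium gives the alkenylchromium 32, which adds to the C7 aldehyde but not to the lactone, the silyl ether or the alkenes. The closest known reaction is the intramolecular Nozaki–Hiyama–Kishi cyclisation of 2-iodoallyl aldehydes to 2-methylenecycloalkanols. Ring B closes by 6-exo-trig attack of C8 on the aldehyde carbon through a chair that is trans-fused to ring A, with the 10β-methyl group and the C6–O bond axial. C7 is the only new stereocentre and is set by the aldehyde rotamer: with the C=O dipole opposed to the axial C6–O bond of the lactone, the chromium alkoxide ends up axial and gives the 7α alcohol. The step therefore needs 7α over 7β selectivity, which the rigid cis-fused lactone and this dipole effect should secure against the 1,3-diaxial contact with the axial C9 chain, while high dilution suppresses intermolecular addition.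

Step 24
Reactants: 33 tricyclic lactone with 7α-hydroxyl
Product: 34 7-O-TBS ether
Conditions: TBSOTf, 2,6-lutidine, CH2Cl2, −78 to 0 °C
Reagents that add atoms: tert-butyldimethylsilyl trifluoromethanesulfonate, CC(C)(C)[Si](C)(C)OS(=O)(=O)C(F)(F)F
Why: Silylation of the hindered axial allylic alcohol with the silyl triflate protects O7 against the hydride, acylation and oxidation steps that follow.

Step 25
Reactants: 34 7-O-TBS ether
Product: 35 6β,19-diol
Conditions: LiAlH4, THF, 0 to 50 °C
Reagents that add atoms: none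
Why: Hydride reduction of the lactone opens the 19,6-bridge to the diol, while the silyl ethers and both alkenes are inert.

Step 26
Reactants: 35 6β,19-diol
Product: 36 19-O-triethylsilyl ether
Conditions: TESCl, imidazole, CH2Cl2, −20 °C
Reagents that add atoms: chlorotriethylsilane, CC[Si](Cl)(CC)CC
Why: Silylation takes the primary C19 hydroxyl selectively, because the axial C6 hydroxyl is shielded by the syn-axial C20 methyl and C19 groups.

Step 27
Reactants: 36 19-O-triethylsilyl ether
Product: 37 6β-benzoate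
Conditions: BzCl, DMAP (cat.), pyridine, 60 °C
Reagents that add atoms: benzoyl chloride, O=C(Cl)c1ccccc1
Why: DMAP-catalysed acylation with the acid chloride at elevated temperature benzoylates the remaining, hindered axial C6 hydroxyl.

Step 28
Reactants: 37 6β-benzoate
Product: 38 6β-benzoate with free 19-alcohol
Conditions: PPTS, MeOH/CH2Cl2, 0 °C
Reagents that add atoms: none
Why: Mild acid methanolysis removes the primary TES ether and leaves the secondary TBS and primary TIPS ethers, and under these non-basic conditions benzoyl migration from O6 to O19 should be slow.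

Step 29
Reactants: 38 6β-benzoate with free 19-alcohol
Product: 39 19-aldehyde
Conditions: Dess–Martin periodinane, CH2Cl2, 23 °C
Reagents that add atoms: none
Why: Dess–Martin oxidation of the neopentyl primary alcohol gives the C19 aldehyde while all other hydroxyl groups are protected.

Step 30
Reactants: 39 19-aldehyde
Product: 40 19-acid (6β-OBz; 7α-OTBS; 15-OTIPS)
Conditions: NaClO2, NaH2PO4, 2-methylbut-2-ene, t-BuOH/H2O, 23 °C
Reagents that add atoms: sodium chlorite, [Na+].[O-]Cl=O
Why: Pinnick oxidation converts the aldehyde into the acid, and the hypochlorite scavenger protects the two alkenes.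

Step 31
Reactants: 40 19-acid
Product: 41 target acid CNP0149011.1
Conditions: HF·pyridine, THF/pyridine, 0 to 23 °C
Reagents that add atoms: none
Why: Fluoride-mediated desilylation removes the TBS and TIPS ethers and leaves the benzoate, the acid and the allylic alcohols untouched, which gives the target.

**Compound list**

1 | hex-5-yn-1-ol | C#CCCCCO | starting material
2 | tert-butyl(hex-5-yn-1-yloxy)dimethylsilane | C#CCCCCO[Si](C)(C)C(C)(C)C | intermediate
3 | (E)-[6-(tert-butyldimethylsilyloxy)-2-methylhex-1-en-1-yl]dimethylalane | C[Al](C)/C=C(\C)CCCCO[Si](C)(C)C(C)(C)C | intermediate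
4 | (E)-7-(tert-butyldimethylsilyloxy)-3-methylhept-2-en-1-ol | OC/C=C(\C)CCCCO[Si](C)(C)C(C)(C)C | intermediate
5 | (E)-7-(tert-butyldimethylsilyloxy)-3-methyl-1-(triisopropylsilyloxy)hept-2-ene | CC(C)(C)[Si](C)(C)OCCCC/C(C)=C/CO[Si](C(C)C)(C(C)C)C(C)C | intermediate
6 | (E)-5-methyl-7-(triisopropylsilyloxy)hept-5-en-1-ol | OCCCC/C(C)=C/CO[Si](C(C)C)(C(C)C)C(C)C | intermediate
7 | (E)-5-methyl-7-(triisopropylsilyloxy)hept-5-enoic acid (C8, C9, C11–C16) | OC(=O)CCC/C(C)=C/CO[Si](C(C)C)(C(C)C)C(C)C | intermediate
8 | (E)-pent-3-en-2-one | C/C=C/C(C)=O | starting material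
9 | (E)-2-(tert-butyldimethylsilyloxy)penta-1,3-diene | C/C=C/C(=C)O[Si](C)(C)C(C)(C)C | intermediate
10 | (5S)-5-[(1S,2R,5S)-menthyloxy]furan-2(5H)-one | O=C1C=C[C@@H](O[C@H]2C[C@@H](C)CC[C@@H]2C(C)C)O1 | starting material
11 | Diels–Alder adduct: ring A with C1=C2 and 2-OTBS, 10β-CH3, 4α-H, 5α-H, cis-fused through C4 and C5 to the lactone C5–C6(=O)–O–C19H(O-menthyl)–C4, menthyloxy group on the face of H4 and H5 | C[C@@H]1C=C(O[Si](C)(C)C(C)(C)C)C[C@@H]2[C@@H](O[C@H]3C[C@@H](C)CC[C@@H]3C(C)C)OC(=O)[C@H]12 | intermediate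
12 | as 11 with the lactone C6=O replaced by the exocyclic enol ether C6=C7H2 | C[C@@H]1C=C(O[Si](C)(C)C(C)(C)C)C[C@@H]2[C@@H](O[C@H]3C[C@@H](C)CC[C@@H]3C(C)C)OC(=C)[C@H]12 | intermediate
13 | B-alkyl-9-BBN: C7H2–B(9-BBN) on C6, H6 on the face of H5 | C[C@@H]1C=C(O[Si](C)(C)C(C)(C)C)C[C@@H]2[C@@H](O[C@H]3C[C@@H](C)CC[C@@H]3C(C)C)O[C@H](CB3C4CCCC3CCC4)[C@H]12 | intermediate
14 | primary alcohol C7H2OH on C6 (H6 cis to H5, C7 cis to C10); 2-OTBS enol ether and 19-menthyloxy acetal as in 11 | C[C@@H]1C=C(O[Si](C)(C)C(C)(C)C)C[C@@H]2[C@@H](O[C@H]3C[C@@H](C)CC[C@@H]3C(C)C)O[C@H](CO)[C@H]12 | intermediate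
15 | 7-O-(4-methoxybenzyl) ether of 14 | C[C@@H]1C=C(O[Si](C)(C)C(C)(C)C)C[C@@H]2[C@@H](O[C@H]3C[C@@H](C)CC[C@@H]3C(C)C)O[C@H](COCc3ccc(OC)cc3)[C@H]12 | intermediate
16 | enone: C2=O, C1=C10 with 10-methyl, 4α-H, 5α-H; oxolane with 6-(PMBOCH2) and 19-menthyloxy as in 15 | CC1=CC(=O)C[C@@H]2[C@@H](O[C@H]3C[C@@H](C)CC[C@@H]3C(C)C)O[C@H](COCc3ccc(OC)cc3)[C@H]12 | intermediate
17 | 2β allylic alcohol from 16 | CC1=C[C@H](O)C[C@@H]2[C@@H](O[C@H]3C[C@@H](C)CC[C@@H]3C(C)C)O[C@H](COCc3ccc(OC)cc3)[C@H]12 | intermediate
18 | 2α ester of the ring A allylic alcohol with acid 7 | CC1=C[C@@H](OC(=O)CCC/C(C)=C/CO[Si](C(C)C)(C(C)C)C(C)C)C[C@@H]2[C@@H](O[C@H]3C[C@@H](C)CC[C@@H]3C(C)C)O[C@H](COCc3ccc(OC)cc3)[C@H]12 | intermediate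
19 | (E)-trimethylsilyl ketene acetal of 18 (C11 chain cis to the allylic oxygen) | CC1=C[C@@H](O/C(O[Si](C)(C)C)=C\CC/C(C)=C/CO[Si](C(C)C)(C(C)C)C(C)C)C[C@@H]2[C@@H](O[C@H]3C[C@@H](C)CC[C@@H]3C(C)C)O[C@H](COCc3ccc(OC)cc3)[C@H]12 | intermediate
20 | trimethylsilyl ester of 21 | C[Si](C)(C)OC(=O)[C@@H](CC/C(C)=C/CO[Si](C(C)C)(C(C)C)C(C)C)[C@@]1(C)C=CC[C@@H]2[C@@H](O[C@H]3C[C@@H](C)CC[C@@H]3C(C)C)O[C@H](COCc3ccc(OC)cc3)[C@H]12 | intermediate
21 | acetal acid: C8 carboxylic acid on C9, C9 and quaternary C10 (10β-CH3, C9 α) configured as in 31, C1=C2, 19-menthyloxy acetal | OC(=O)[C@@H](CC/C(C)=C/CO[Si](C(C)C)(C(C)C)C(C)C)[C@@]1(C)C=CC[C@@H]2[C@@H](O[C@H]3C[C@@H](C)CC[C@@H]3C(C)C)O[C@H](COCc3ccc(OC)cc3)[C@H]12 | intermediate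
22 | lactol acid: as 21 with C19 hemiacetal (both anomers) | OC(=O)[C@@H](CC/C(C)=C/CO[Si](C(C)C)(C(C)C)C(C)C)[C@@]1(C)C=CC[C@@H]2C(O)O[C@H](COCc3ccc(OC)cc3)[C@H]12 | intermediate
23 | lactol acid with saturated ring A | OC(=O)[C@@H](CC/C(C)=C/CO[Si](C(C)C)(C(C)C)C(C)C)[C@@]1(C)CCC[C@@H]2C(O)O[C@H](COCc3ccc(OC)cc3)[C@H]12 | intermediate
24 | lactone acid: cis-fused γ-lactone C19(=O)–O–C6, 4α-H | OC(=O)[C@@H](CC/C(C)=C/CO[Si](C(C)C)(C(C)C)C(C)C)[C@@]1(C)CCC[C@@H]2C(=O)O[C@H](COCc3ccc(OC)cc3)[C@H]12 | intermediate
25 | lactone acid with quaternary C4 (4α-CH3, C19 β) | OC(=O)[C@@H](CC/C(C)=C/CO[Si](C(C)C)(C(C)C)C(C)C)[C@@]1(C)CCC[C@]2(C)C(=O)O[C@H](COCc3ccc(OC)cc3)[C@H]12 | intermediate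
26 | acid chloride of 25 | ClC(=O)[C@@H](CC/C(C)=C/CO[Si](C(C)C)(C(C)C)C(C)C)[C@@]1(C)CCC[C@]2(C)C(=O)O[C@H](COCc3ccc(OC)cc3)[C@H]12 | intermediate
27 | methyl ketone: C8(=O)C17H3 on C9 | CC(=O)[C@@H](CC/C(C)=C/CO[Si](C(C)C)(C(C)C)C(C)C)[C@@]1(C)CCC[C@]2(C)C(=O)O[C@H](COCc3ccc(OC)cc3)[C@H]12 | intermediate
28 | enol triflate: C8(OTf)=C17H2 | C=C(OS(=O)(=O)C(F)(F)F)[C@@H](CC/C(C)=C/CO[Si](C(C)C)(C(C)C)C(C)C)[C@@]1(C)CCC[C@]2(C)C(=O)O[C@H](COCc3ccc(OC)cc3)[C@H]12 | intermediate
29 | alkenyl iodide C8(I)=C17H2 with 7-O-PMB | C=C(I)[C@@H](CC/C(C)=C/CO[Si](C(C)C)(C(C)C)C(C)C)[C@@]1(C)CCC[C@]2(C)C(=O)O[C@H](COCc3ccc(OC)cc3)[C@H]12 | intermediate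
30 | alkenyl iodide with free C7 alcohol | C=C(I)[C@@H](CC/C(C)=C/CO[Si](C(C)C)(C(C)C)C(C)C)[C@@]1(C)CCC[C@]2(C)C(=O)O[C@H](CO)[C@H]12 | intermediate
31 | ring A lactone aldehyde with the C9 side chain and the C8 alkenyl iodide (precursor of the key step) | C=C(I)[C@@H](CC/C(C)=C/CO[Si](C(C)C)(C(C)C)C(C)C)[C@@]1(C)CCC[C@]2(C)C(=O)O[C@H](C=O)[C@H]12 | intermediate
32 | alkenylchromium dichloride from 31 (C8–CrCl2) | C=C([Cr](Cl)Cl)[C@@H](CC/C(C)=C/CO[Si](C(C)C)(C(C)C)C(C)C)[C@@]1(C)CCC[C@]2(C)C(=O)O[C@H](C=O)[C@H]12 | intermediate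
33 | tricyclic 19,6β-lactone: 7α-hydroxy, 8(17)-methylene, 9β-H, 13E, 15-O-TIPS | C=C1[C@@H](CC/C(C)=C/CO[Si](C(C)C)(C(C)C)C(C)C)[C@@]2(C)CCC[C@]3(C)C(=O)O[C@@H]([C@H]23)[C@H]1O | intermediate
34 | 7-O-TBS ether of 33 | C=C1[C@@H](CC/C(C)=C/CO[Si](C(C)C)(C(C)C)C(C)C)[C@@]2(C)CCC[C@]3(C)C(=O)O[C@@H]([C@H]23)[C@H]1O[Si](C)(C)C(C)(C)C | intermediate
35 | 6β,19-diol (7α-OTBS, 15-OTIPS) | C=C1[C@@H](CC/C(C)=C/CO[Si](C(C)C)(C(C)C)C(C)C)[C@@]2(C)CCC[C@](C)(CO)[C@@H]2[C@H](O)[C@H]1O[Si](C)(C)C(C)(C)C | intermediate
36 | 19-O-triethylsilyl ether of 35 | C=C1[C@@H](CC/C(C)=C/CO[Si](C(C)C)(C(C)C)C(C)C)[C@@]2(C)CCC[C@](C)(CO[Si](CC)(CC)CC)[C@@H]2[C@H](O)[C@H]1O[Si](C)(C)C(C)(C)C | intermediate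
37 | 6β-benzoate of 36 | C=C1[C@@H](CC/C(C)=C/CO[Si](C(C)C)(C(C)C)C(C)C)[C@@]2(C)CCC[C@](C)(CO[Si](CC)(CC)CC)[C@@H]2[C@H](OC(=O)c3ccccc3)[C@H]1O[Si](C)(C)C(C)(C)C | intermediate
38 | 6β-benzoate with free 19-alcohol | C=C1[C@@H](CC/C(C)=C/CO[Si](C(C)C)(C(C)C)C(C)C)[C@@]2(C)CCC[C@](C)(CO)[C@@H]2[C@H](OC(=O)c3ccccc3)[C@H]1O[Si](C)(C)C(C)(C)C | intermediate
39 | 19-aldehyde | C=C1[C@@H](CC/C(C)=C/CO[Si](C(C)C)(C(C)C)C(C)C)[C@@]2(C)CCC[C@](C)(C=O)[C@@H]2[C@H](OC(=O)c3ccccc3)[C@H]1O[Si](C)(C)C(C)(C)C | intermediate
40 | 19-acid (6β-OBz, 7α-OTBS, 15-OTIPS) | C=C1[C@@H](CC/C(C)=C/CO[Si](C(C)C)(C(C)C)C(C)C)[C@@]2(C)CCC[C@](C)(C(=O)O)[C@@H]2[C@H](OC(=O)c3ccccc3)[C@H]1O[Si](C)(C)C(C)(C)C | intermediate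
41 | 6β-benzoyloxy-7α,15-dihydroxy-9βH-labda-8(17),13E-dien-19-oic acid (CNP0149011.1) | C=C1[C@@H](CC/C(C)=C/CO)[C@@]2(C)CCC[C@](C)(C(=O)O)[C@@H]2[C@H](OC(=O)c2ccccc2)[C@H]1O | target

**Step count and risks**

Total step count: 31. Longest linear sequence: 26 steps (steps 6 to 31, from 8 to 41); the acid 7 (steps 1 to 5) joins in step 13.

The three steps most likely to fail:

First, step 23. The carbonyl addition may run through the other aldehyde rotamer and give the 7β alcohol (poor facial selectivity at C7), or the alkenylchromium may be protonated before it closes the ring. The fallback takes the C7 centre out of the ring closure and sets it under reagent control. It sets out from 33 as obtained (a mixture of C7 epimers): Dess–Martin oxidation gives the 7-ketone F1. Corey–Bakshi–Shibata reduction ((S)-2-methyl-CBS-oxazaborolidine, catecholborane, toluene, −78 °C), a 1,2-reduction in which the alkene-bearing C8 side acts as the large group, then returns the 7α alcohol 33.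

Second, step 14. The rearrangement may leak through the boat transition state or through the (Z)-ketene acetal, which erodes the configuration at C9, and the hindered C10 terminus may slow the shift. The fallback replaces substrate control by a silicon ketene acetal with reagent control by a chiral boron ketene acetal. It sets out from 18: enolisation with trans-2-bromo-4,5-diphenyl-1,3-bis(4-methylphenylsulfonyl)-1,3,2-diazaborolidine and Et3N (toluene/hexane, −78 °C) gives the boron ketene acetal F2. The controller enantiomer that matches the α-face delivery fixed by C2 is the one to use. The [3,3] shift of F2 at −20 °C runs through a tight chair enforced by the sulfonamide groups, and hydrolytic work-up gives the acetal acid 21, which re-enters the route in the acetic acid treatment of step 14.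

Third, step 13. The activated allylic alcohol may ionise, or react by SN2′ substitution or elimination to a diene, instead of clean inversion at C2. The fallback makes the α alcohol directly and esterifies it with retention. It sets out from 16: Corey–Bakshi–Shibata reduction with (R)-2-methyl-CBS-oxazaborolidine and catecholborane (toluene, −78 °C) gives the 2α allylic alcohol F3 under reagent control, and carbodiimide esterification with 7 (DCC, DMAP, CH2Cl2) gives 18.

Further compounds
F1 | step 23 | 7-ketone of 33 (7-oxo-8(17)-ene 19,6β-lactone, 15-O-TIPS) | C=C1[C@@H](CC/C(C)=C/CO[Si](C(C)C)(C(C)C)C(C)C)[C@@]2(C)CCC[C@]3(C)C(=O)O[C@@H]([C@H]23)C1=O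
F2 | step 14 | boron ketene acetal of 18 carrying the trans-4,5-diphenyl-1,3-bis(4-methylphenylsulfonyl)-1,3,2-diazaborolidin-2-yl group on the enolate oxygen (configuration of this controller not encoded in the SMILES) | CC1=C[C@@H](O/C(OB3N(S(=O)(=O)c4ccc(C)cc4)C(c4ccccc4)C(c4ccccc4)N3S(=O)(=O)c3ccc(C)cc3)=C\CC/C(C)=C/CO[Si](C(C)C)(C(C)C)C(C)C)C[C@@H]2[C@@H](O[C@H]3C[C@@H](C)CC[C@@H]3C(C)C)O[C@H](COCc3ccc(OC)cc3)[C@H]12
F3 | step 13 | 2α allylic alcohol (C2 epimer of 17) | CC1=C[C@@H](O)C[C@@H]2[C@@H](O[C@H]3C[C@@H](C)CC[C@@H]3C(C)C)O[C@H](COCc3ccc(OC)cc3)[C@H]12
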